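**Retrosynthetic overview**
- Target 16 ⇒ resorcinol 9 + HC(OEt)3 (supplies C4) + acyclic triketide 13 in one flask: the dihydropyranone (ring C) and the coumarin lactone (ring B) both close there, with the citrinin-type quinone methide 14 acting as a masked salicylaldehyde.
- 13 ⇒ methyl acetoacetate 10 (dianion) + ethyl (S)-3-hydroxybutanoate 11; the pyranone stereocentre comes from the chiral pool.
- 9 ⇒ aryllithium 7 + (2R,3R)-2,3-epoxybutane 6 (both side-chain stereocentres set in one SN2 opening), then O-demethylation.
- Bromide 5 ⇒ 2,6-dimethoxytoluene 1 by meta C–H borylation/bromination, then ortho-lithiation/methylation.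
- Ring order: ring A is bought; in the last flask a transient pyran ring forms, then ring C, then ring B (the pyran ring reopens).

Assumptions: 6 and 11 are bought as single enantiomers; a sequence run in one flask without work-up counts as one step. Read from the SMILES, the target is the erythro (2R,3R) side-chain isomer with a (2S) dihydropyranone. The route is designed on paper and has not been run.

**Step 1**
Reactants: 1 2,6-dimethoxytoluene
Product: 3 5-bromo-1,3-dimethoxy-2-methylbenzene, via arylboronate 2 (not isolated)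
Conditions: [Ir(OMe)(cod)]2 (1 mol %), 4,4'-di-tert-butyl-2,2'-bipyridine (2 mol %), B2pin2 (0.6 equiv), THF, 80 °C; evaporate; CuBr2 (3 equiv), MeOH/H2O 1:1, 80 °C
Reagents that add atoms: CuBr2, [Cu+2].[Br-].[Br-]; bis(pinacolato)diboron, CC1(C)OB(OC1(C)C)B1OC(C)(C)C(C)(C)O1 (its boron stays only in 2)
Why: Sterically controlled iridium-catalysed C–H borylation hits the only ring C–H without an ortho substituent, and CuBr2 then replaces the boronate by bromine at the same carbon (one-pot borylation/ipso-bromodeboronation).

**Step 2**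
Reactants: 3 5-bromo-1,3-dimethoxy-2-methylbenzene
Product: 5 1-bromo-3,5-dimethoxy-2,4-dimethylbenzene, via aryllithium 4 (not isolated)
Conditions: LiN(i-Pr)2 (1.2 equiv), THF, −78 °C, 1 h; MeI (2 equiv), −78 → 0 °C
Reagents that add atoms: iodomethane, CI
Why: Directed ortho-metalation removes a ring proton flanked by Br and OMe (the two ring protons of 3 are equivalent, so only one regioisomer can form), and the ortho-bromoaryllithium is methylated at −78 °C before it can lose LiBr.

**Step 3**
Reactants: 5 1-bromo-3,5-dimethoxy-2,4-dimethylbenzene; 6 (2R,3R)-2,3-dimethyloxirane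
Product: 8 (2R,3R)-3-(3,5-dimethoxy-2,4-dimethylphenyl)butan-2-ol, via aryllithium 7 (not isolated)
Conditions: n-BuLi (1.05 equiv), THF, −78 °C, 30 min; 6 (1.5 equiv), then BF3·OEt2 (1.5 equiv), −78 °C, 2 h; aq NH4Cl
Reagents that add atoms: none
Why: Li–Br exchange followed by BF3-promoted SN2 opening of the C2-symmetric trans-epoxide (Eis–Ganem conditions) inverts the attacked carbon and leaves the carbinol carbon untouched, which gives the erythro (2R,3R) alcohol whichever epoxide carbon is attacked.

**Step 4**
Reactants: 8 (2R,3R)-3-(3,5-dimethoxy-2,4-dimethylphenyl)butan-2-ol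
Product: 9 5-[(2R,3R)-3-hydroxybutan-2-yl]-2,4-dimethylbenzene-1,3-diol
Conditions: BBr3 (4 equiv), CH2Cl2, −78 → 0 °C; MeOH, then aq NaHCO3
Reagents that add atoms: none
Why: BBr3 cleaves both aryl methyl ethers (Lewis-acid-assisted SN2 demethylation by bromide), while the secondary alcohol is only held as a borate that is hydrolysed on work-up, so neither stereocentre is touched.

**Step 5**
Reactants: 10 methyl acetoacetate; 11 ethyl (3S)-3-hydroxybutanoate
Product: 13 methyl (7S)-7-hydroxy-3,5-dioxooctanoate, via acetoacetate dianion 12 (not isolated)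
Conditions: 10 (3.3 equiv), NaH (3.3 equiv), THF, 0 °C; n-BuLi (3.3 equiv), 0 °C; 11 (1 equiv), −78 → −20 °C; AcOH, −78 °C, cold pH 5 work-up
Reagents that add atoms: none
Why: Claisen acylation of the γ-carbon of the acetoacetate dianion by the ester (Huckin–Weiler), run with excess dianion so that one equivalent deprotonates the free OH as in excess-enolate Claisen condensations of unprotected β-hydroxy esters; the stereocentre comes from 11 and is not α to a carbonyl.

**Step 6**
Reactants: 9 5-[(2R,3R)-3-hydroxybutan-2-yl]-2,4-dimethylbenzene-1,3-diol; 13 methyl (7S)-7-hydroxy-3,5-dioxooctanoate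
Product: 16 7-hydroxy-5-[(2R,3R)-3-hydroxybutan-2-yl]-6,8-dimethyl-3-[(2S)-2-methyl-4-oxo-3,4-dihydro-2H-pyran-6-yl]-2H-chromen-2-one, via quinone methide 14 (not isolated), via pyranone ester 15 (not isolated)
Conditions: HC(OEt)3 (3 equiv), TFA/CH2Cl2 1:4, 0 °C → rt, 2 h; evaporate (toluene chase); 13 (1.2 equiv), TFA (0.1 equiv), CH2Cl2, rt, 1 h; then EtOH, piperidine (0.4 equiv), AcOH (0.2 equiv), 45 °C, 12 h
Reagents that add atoms: triethyl orthoformate, CCOC(OCC)OCC
Why: Proposed new method: the orthoformate C-formylates the only free ring carbon of 9 and the side-chain OH closes the pyran to quinone methide 14 (the ring closure that ends the classical citrinin synthesis), catalytic acid cyclodehydrates the δ-hydroxy-β-diketone 13 to dihydropyranone 15 (ring C, which also removes the competing C4 methylene), and under piperidinium acetate the dienolate of 15 adds 1,6 to C1 of 14, the pyran reopens by E1cB (retro-oxa-Michael) and the ortho phenol lactonises with loss of MeOH (ring B), which is a Knoevenagel–lactonisation coumarin synthesis with 14 in place of the salicylaldehyde; no stereocentre is formed or made labile.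

**Compound list**
1 | 2,6-dimethoxytoluene (1,3-dimethoxy-2-methylbenzene) | COc1cccc(OC)c1C | starting material
2 | 2-(3,5-dimethoxy-4-methylphenyl)-4,4,5,5-tetramethyl-1,3,2-dioxaborolane | COc1cc(cc(OC)c1C)B1OC(C)(C)C(C)(C)O1 | intermediate
3 | 5-bromo-1,3-dimethoxy-2-methylbenzene | COc1cc(Br)cc(OC)c1C | intermediate
4 | (6-bromo-2,4-dimethoxy-3-methylphenyl)lithium | [Li]c1c(Br)cc(OC)c(C)c1OC | intermediate
5 | 1-bromo-3,5-dimethoxy-2,4-dimethylbenzene | COc1cc(Br)c(C)c(OC)c1C | intermediate
6 | (2R,3R)-2,3-dimethyloxirane (trans-2,3-epoxybutane) | C[C@H]1O[C@@H]1C | starting material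
7 | (3,5-dimethoxy-2,4-dimethylphenyl)lithium | [Li]c1cc(OC)c(C)c(OC)c1C | intermediate
8 | (2R,3R)-3-(3,5-dimethoxy-2,4-dimethylphenyl)butan-2-ol | COc1cc([C@@H](C)[C@@H](C)O)c(C)c(OC)c1C | intermediate
9 | 5-[(2R,3R)-3-hydroxybutan-2-yl]-2,4-dimethylbenzene-1,3-diol | Cc1c(O)c(C)c(O)cc1[C@@H](C)[C@@H](C)O | intermediate
10 | methyl acetoacetate | COC(=O)CC(C)=O | starting material
11 | ethyl (3S)-3-hydroxybutanoate | CCOC(=O)C[C@H](C)O | starting material
12 | methyl acetoacetate dianion, sodium lithium salt | [Na+].[Li+].COC(=O)[CH-]C(=O)[CH2-] | intermediate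
13 | methyl (7S)-7-hydroxy-3,5-dioxooctanoate | COC(=O)CC(=O)CC(=O)C[C@H](C)O | intermediate
14 | (3R,4R)-8-hydroxy-3,4,5,7-tetramethyl-3,4-dihydro-6H-isochromen-6-one | CC1=C2[C@@H](C)[C@@H](C)OC=C2C(O)=C(C)C1=O | intermediate
15 | methyl 2-[(2S)-2-methyl-4-oxo-3,4-dihydro-2H-pyran-6-yl]acetate | COC(=O)CC1=CC(=O)C[C@H](C)O1 | intermediate
16 | 7-hydroxy-5-[(2R,3R)-3-hydroxybutan-2-yl]-6,8-dimethyl-3-[(2S)-2-methyl-4-oxo-3,4-dihydro-2H-pyran-6-yl]-2H-chromen-2-one | Cc1c(O)c(C)c2oc(=O)c(C3=CC(=O)C[C@H](C)O3)cc2c1[C@@H](C)[C@@H](C)O | target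

**Step count**
Total: 6 steps. Longest linear sequence: 5 steps (steps 1, 2, 3, 4, 6); step 5 is the side branch.

**Steps most likely to fail, with fallbacks**

Step 6 (one-flask cascade). The main risks are:
- orthoformate carried over into the condensation;
- C-alkylation of the pyranone enone carbon by protonated 14 during the acid stage;
- partial racemisation of the pyranone centre by retro-oxa-Michael under the amine.

Fallback, setting out from 9 and 13 and coming back at 16: the C4 carbon is placed on the pyranone partner instead of the arene. 13 is cyclodehydrated on its own (TsOH, CH2Cl2) to isolated 15. 15 is condensed with Me2NCH(OMe)2 to give methyl 3-(dimethylamino)-2-[(2S)-2-methyl-4-oxo-3,4-dihydro-2H-pyran-6-yl]prop-2-enoate F1 (E/Z immaterial). Heating 9 with F1 in AcOH with catalytic TFA gives 16 by Pechmann-type attack of the only free ring carbon of 9 on the aminomethylene carbon, loss of Me2NH and lactonisation. Rings C and B are then made in separate operations.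

Step 3 (hindered aryllithium with an internal epoxide). Risks are competing reaction of ArLi with BF3 and Lewis-acid rearrangement of the epoxide. Fallback, setting out from 5 and coming back at 8: 5 is converted with Mg in THF to (3,5-dimethoxy-2,4-dimethylphenyl)magnesium bromide F2. With CuI (10 mol %), F2 opens purchased (4R,5R)-4,5-dimethyl-1,3,2-dioxathiolane 2,2-dioxide (the cyclic sulfate of (2R,3R)-butane-2,3-diol) by SN2 with inversion. This gives (2R,3R)-3-(3,5-dimethoxy-2,4-dimethylphenyl)butan-2-yl hydrogen sulfate F3 (formed as its magnesium salt). Hydrolysis with catalytic H2SO4 and water in THF (S–O cleavage, retention) gives 8 with the same configuration as the epoxide route.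

Step 5 (dianion acylation with the unprotected hydroxy ester). The risk is low conversion of the alkoxide-bearing ester and self-condensation of the dianion. Fallback, setting out from 11 and coming back at 13: 11 is converted with MeNHOMe·HCl and i-PrMgCl to (3S)-3-hydroxy-N-methoxy-N-methylbutanamide F4. The lithium dienolate of purchased 2,2,6-trimethyl-4H-1,3-dioxin-4-one (LiN(SiMe3)2, 3 equiv, THF, −78 °C) is acylated at its γ-carbon by F4 to give 6-[(4S)-4-hydroxy-2-oxopentyl]-2,2-dimethyl-4H-1,3-dioxin-4-one F5. Heating F5 in toluene/MeOH at 100 °C (sealed) expels acetone, and the acylketene is trapped by MeOH to give 13.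

**Further compounds**
F1 | step 6 | methyl 3-(dimethylamino)-2-[(2S)-2-methyl-4-oxo-3,4-dihydro-2H-pyran-6-yl]prop-2-enoate | COC(=O)C(=CN(C)C)C1=CC(=O)C[C@H](C)O1
F2 | step 3 | (3,5-dimethoxy-2,4-dimethylphenyl)magnesium bromide | COc1cc([Mg]Br)c(C)c(OC)c1C
F3 | step 3 | (2R,3R)-3-(3,5-dimethoxy-2,4-dimethylphenyl)butan-2-yl hydrogen sulfate | COc1cc([C@@H](C)[C@@H](C)OS(=O)(=O)O)c(C)c(OC)c1C
F4 | step 5 | (3S)-3-hydroxy-N-methoxy-N-methylbutanamide | CON(C)C(=O)C[C@H](C)O
F5 | step 5 | 6-[(4S)-4-hydroxy-2-oxopentyl]-2,2-dimethyl-4H-1,3-dioxin-4-one | CC1(C)OC(=O)C=C(CC(=O)C[C@H](C)O)O1
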